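**Strategy.** The synthesis rests on reading the pendant ring C1′–C6′ (benzofuranyl on C1′, prenyl on C2′ and C6′, hydroxyls on C3′ and C5′) as a dehydrogenated cyclohexane-1,3-dione. One base-mediated Michael–Claisen annulation of a benzofuran-2-ylmethylidene methyl ketone with diethyl prenylmalonate forms C1′–C6′ and C4′–C5′, closes this ring and places all five substituents, which makes any regioselective substitution on that arene unnecessary. The enone precursor already holds the MOM-protected 6-hydroxy-7-prenylbenzofuran and the C2′ prenyl group and is made by Horner–Wadsworth–Emmons olefination of the benzofuran-2-carbaldehyde. Ester removal, DDQ dehydrogenation of a bis-silyl dienol ether and acid-free deprotection complete the route.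

Key step: step 9

Remark: the target has no stereocentre and no stereogenic double bond, so it is achiral and needs no enantiocontrol; the sp3 centres created in step 9 are left uncontrolled because step 11 erases them. Abbreviations: prenyl = 3-methylbut-2-en-1-yl, MOM = methoxymethyl, TBS = tert-butyldimethylsilyl.

**Step 1**
Reactants: 1 2,4-dihydroxybenzaldehyde; 2 prenyl bromide
Product: 3 2,4-dihydroxy-3-prenylbenzaldehyde
Conditions: KOH, H2O, 0 °C → rt
Reagents that add atoms: none
Why: Phenolate C-alkylation in water, where solvation of the oxygens suppresses ether formation and C3, activated by both oxygens, is the most nucleophilic carbon; the 5-prenyl isomer and O-prenyl ethers should be removable by chromatography.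

**Step 2**
Reactants: 3 2,4-dihydroxy-3-prenylbenzaldehyde
Product: 4 2-hydroxy-4-(methoxymethoxy)-3-prenylbenzaldehyde
Conditions: MOMCl (1.1 equiv), K2CO3, acetone, 0 °C → rt
Reagents that add atoms: chloromethyl methyl ether, COCCl
Why: Williamson-type MOM protection should occur only at the 4-OH, because the 2-OH is held in a hydrogen bond to the formyl group and is much less nucleophilic.

**Step 3**
Reactants: 4 2-hydroxy-4-(methoxymethoxy)-3-prenylbenzaldehyde; 5 ethyl bromoacetate
Product: 8 ethyl 6-(methoxymethoxy)-7-prenylbenzofuran-2-carboxylate, via aryloxyacetate 6 (not isolated), via aldol adduct 7 (not isolated)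
Conditions: K2CO3, DMF, 100 °C
Reagents that add atoms: none
Why: Rap–Stoermer-type benzofuran synthesis: O-alkylation of the salicylaldehyde phenoxide, intramolecular aldol addition of the aryloxyacetate CH2 to the ortho formyl group and dehydration to the aromatic furan, which places the former C3 prenyl at C7 and the MOM ether at C6.

**Step 4**
Reactants: 8 ethyl 6-(methoxymethoxy)-7-prenylbenzofuran-2-carboxylate
Product: 9 [6-(methoxymethoxy)-7-prenylbenzofuran-2-yl]methanol
Conditions: LiAlH4, THF, 0 °C
Reagents that add atoms: none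
Why: Hydride reduction of the ester to the primary alcohol; the MOM acetal, the isolated alkene and the benzofuran are inert to LiAlH4.

**Step 5**
Reactants: 9 [6-(methoxymethoxy)-7-prenylbenzofuran-2-yl]methanol
Product: 10 6-(methoxymethoxy)-7-prenylbenzofuran-2-carbaldehyde
Conditions: MnO2, CH2Cl2, rt
Reagents that add atoms: none
Why: Manganese dioxide oxidation of the activated (hetero)benzylic alcohol stops at the aldehyde and leaves the trisubstituted alkene and the acetal untouched.

**Step 6**
Reactants: 11 diethyl (2-oxopropyl)phosphonate; 2 prenyl bromide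
Product: 12 diethyl (6-methyl-2-oxohept-5-en-3-yl)phosphonate (racemic)
Conditions: NaH, THF, 0 °C; then 2, 0 °C → rt
Reagents that add atoms: none
Why: SN2 C-alkylation of the sodium salt of the β-ketophosphonate with the reactive allylic bromide at the doubly activated carbon; a slight excess of 11 limits dialkylation.

**Step 7**
Reactants: 10 6-(methoxymethoxy)-7-prenylbenzofuran-2-carbaldehyde; 12 diethyl (6-methyl-2-oxohept-5-en-3-yl)phosphonate
Product: 13 (3E)-3-{[6-(methoxymethoxy)-7-prenylbenzofuran-2-yl]methylidene}-6-methylhept-5-en-2-one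
Conditions: NaH, THF, 0 °C → reflux
Reagents that add atoms: none
Why: Horner–Wadsworth–Emmons olefination of a non-enolisable aryl aldehyde with an α-branched β-ketophosphonate fixes the prenyl group on the enone α-carbon and should favour the E isomer (aryl anti to acetyl); any Z isomer can be carried on because the geometry is lost in step 9.

**Step 8**
Reactants: 14 diethyl malonate; 2 prenyl bromide
Product: 15 diethyl prenylmalonate
Conditions: NaOEt, EtOH, 0 °C → rt (14 in excess), distillation
Reagents that add atoms: none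
Why: Malonic ester alkylation; excess malonate suppresses the dialkylated product.

**Step 9**
Reactants: 13 (3E)-3-{[6-(methoxymethoxy)-7-prenylbenzofuran-2-yl]methylidene}-6-methylhept-5-en-2-one; 15 diethyl prenylmalonate
Product: 17 ethyl 2-[6-(methoxymethoxy)-7-prenylbenzofuran-2-yl]-4,6-dioxo-1,3-diprenylcyclohexane-1-carboxylate (diastereomer mixture), via Michael adduct 16 (not isolated)
Conditions: 15 (1.5 equiv), NaOEt (1.5 equiv), EtOH, reflux; then AcOH, 0 °C
Reagents that add atoms: none
Why: Ethoxide forms the sodium salt of 15, which adds reversibly to the β-carbon of 13 (bond C1′–C6′) to give 16; proton exchange then moves the enolate to the methyl group, which attacks one of the geminal esters in a Claisen condensation (bond C4′–C5′) with loss of ethoxide. The closest known reaction type is the Michael–Claisen annulation of enones with malonates used for dimedone and 5-aryl- or 5-furylcyclohexane-1,3-diones, including alkylmalonates. The ring closes in a favoured 6-(enolendo)-exo-trig mode, whereas the enolate at the prenyl-bearing α-carbon could only form a four-membered ring and is unproductive. Three sp3 centres (C1, C2, C3 of the cyclohexane) arise with no controlling element and as a mixture, which is accepted because all become sp2 by step 11. The step needs conjugate addition and closure to outrun retro-Michael cleavage of a congested adduct (a quaternary carbon beside the benzofuranyl-bearing carbon); the closure is intramolecular and ethoxide deprotonates the product 1,3-dione irreversibly, which drains the equilibrium. The fully substituted malonate cannot undergo Knoevenagel condensation, and the base-stable MOM ether prevents a phenoxide from deactivating the vinylogous acceptor.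

**Step 10**
Reactants: 17 ethyl 2-[6-(methoxymethoxy)-7-prenylbenzofuran-2-yl]-4,6-dioxo-1,3-diprenylcyclohexane-1-carboxylate
Product: 19 5-[6-(methoxymethoxy)-7-prenylbenzofuran-2-yl]-4,6-diprenylcyclohexane-1,3-dione (diastereomer mixture), via β-keto acid 18 (not isolated)
Conditions: KOH, EtOH/H2O, reflux; then AcOH, 60 °C
Reagents that add atoms: none
Why: Ester saponification followed by β-keto acid decarboxylation; the dione is present as its enolate, so hydroxide should attack the ester and not a ring carbonyl, and acetic acid is too weak to cleave the MOM ether or cyclise the prenyl groups.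

**Step 11**
Reactants: 19 5-[6-(methoxymethoxy)-7-prenylbenzofuran-2-yl]-4,6-diprenylcyclohexane-1,3-dione
Product: 21 2-[3,5-bis(tert-butyldimethylsilyloxy)-2,6-diprenylphenyl]-6-(methoxymethoxy)-7-prenylbenzofuran, via bis-silyl dienol ether 20 (not isolated)
Conditions: TBSOTf (2.5 equiv), Et3N, CH2Cl2, 0 °C → rt; evaporation, pentane filtration; then DDQ (1.05 equiv), 2,4,6-collidine, PhH, 0 °C → rt
Reagents that add atoms: tert-butyldimethylsilyl trifluoromethanesulfonate, CC(C)(C)[Si](C)(C)OS(=O)(=O)C(F)(F)F
Why: Soft enolisation silylates both dione oxygens to the cyclohexa-1,3-diene 20, from which DDQ removes hydride at the doubly activated benzofuranyl-bearing carbon and then a proton (dehydrogenative aromatisation of a cyclohexadiene), while both new phenols stay silylated and so cannot undergo DDQ-mediated chromene formation with the neighbouring prenyl groups.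

**Step 12**
Reactants: 21 2-[3,5-bis(tert-butyldimethylsilyloxy)-2,6-diprenylphenyl]-6-(methoxymethoxy)-7-prenylbenzofuran
Product: 23 5-(6-hydroxy-7-prenylbenzofuran-2-yl)-4,6-diprenylbenzene-1,3-diol (target), via tris-silyl ether 22 (not isolated)
Conditions: TMSOTf, 2,2′-bipyridyl, CH2Cl2, 0 °C → rt; then TBAF, AcOH, THF, 0 °C
Reagents that add atoms: none
Why: Silyl triflate/2,2′-bipyridyl cleavage of the aryl MOM ether exchanges it for a TMS ether without Brønsted acid, so the ortho-prenyl phenols cannot cyclise to chromans, and buffered fluoride desilylation then removes the transient TMS and both TBS groups.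

**Compound list**
1 | 2,4-dihydroxybenzaldehyde | O=Cc1ccc(O)cc1O | starting material
2 | prenyl bromide (1-bromo-3-methylbut-2-ene) | CC(C)=CCBr | starting material
3 | 2,4-dihydroxy-3-prenylbenzaldehyde | O=Cc1ccc(O)c(CC=C(C)C)c1O | intermediate
4 | 2-hydroxy-4-(methoxymethoxy)-3-prenylbenzaldehyde | O=Cc1ccc(OCOC)c(CC=C(C)C)c1O | intermediate
5 | ethyl bromoacetate | CCOC(=O)CBr | starting material
6 | ethyl 2-[6-formyl-3-(methoxymethoxy)-2-prenylphenoxy]acetate | CCOC(=O)COc1c(C=O)ccc(OCOC)c1CC=C(C)C | intermediate
7 | ethyl 3-hydroxy-6-(methoxymethoxy)-7-prenyl-2,3-dihydrobenzofuran-2-carboxylate (stereoisomer mixture) | CCOC(=O)C1Oc2c(CC=C(C)C)c(OCOC)ccc2C1O | intermediate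
8 | ethyl 6-(methoxymethoxy)-7-prenylbenzofuran-2-carboxylate | CCOC(=O)c1cc2ccc(OCOC)c(CC=C(C)C)c2o1 | intermediate
9 | [6-(methoxymethoxy)-7-prenylbenzofuran-2-yl]methanol | OCc1cc2ccc(OCOC)c(CC=C(C)C)c2o1 | intermediate
10 | 6-(methoxymethoxy)-7-prenylbenzofuran-2-carbaldehyde | O=Cc1cc2ccc(OCOC)c(CC=C(C)C)c2o1 | intermediate
11 | diethyl (2-oxopropyl)phosphonate | CC(=O)CP(=O)(OCC)OCC | starting material
12 | diethyl (6-methyl-2-oxohept-5-en-3-yl)phosphonate (racemic) | CC(=O)C(CC=C(C)C)P(=O)(OCC)OCC | intermediate
13 | (3E)-3-{[6-(methoxymethoxy)-7-prenylbenzofuran-2-yl]methylidene}-6-methylhept-5-en-2-one | CC(=O)/C(CC=C(C)C)=C/c1cc2ccc(OCOC)c(CC=C(C)C)c2o1 | intermediate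
14 | diethyl malonate | CCOC(=O)CC(=O)OCC | starting material
15 | diethyl prenylmalonate | CCOC(=O)C(CC=C(C)C)C(=O)OCC | intermediate
16 | diethyl 2-{2-acetyl-1-[6-(methoxymethoxy)-7-prenylbenzofuran-2-yl]-5-methylhex-4-en-1-yl}-2-prenylmalonate (diastereomer mixture) | CCOC(=O)C(CC=C(C)C)(C(=O)OCC)C(c1cc2ccc(OCOC)c(CC=C(C)C)c2o1)C(CC=C(C)C)C(C)=O | intermediate
17 | ethyl 2-[6-(methoxymethoxy)-7-prenylbenzofuran-2-yl]-4,6-dioxo-1,3-diprenylcyclohexane-1-carboxylate (diastereomer mixture) | CCOC(=O)C1(CC=C(C)C)C(=O)CC(=O)C(CC=C(C)C)C1c1cc2ccc(OCOC)c(CC=C(C)C)c2o1 | intermediate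
18 | 2-[6-(methoxymethoxy)-7-prenylbenzofuran-2-yl]-4,6-dioxo-1,3-diprenylcyclohexane-1-carboxylic acid (diastereomer mixture) | OC(=O)C1(CC=C(C)C)C(=O)CC(=O)C(CC=C(C)C)C1c1cc2ccc(OCOC)c(CC=C(C)C)c2o1 | intermediate
19 | 5-[6-(methoxymethoxy)-7-prenylbenzofuran-2-yl]-4,6-diprenylcyclohexane-1,3-dione (diastereomer mixture) | O=C1CC(=O)C(CC=C(C)C)C(c2cc3ccc(OCOC)c(CC=C(C)C)c3o2)C1CC=C(C)C | intermediate
20 | 2-[3,5-bis(tert-butyldimethylsilyloxy)-2,6-diprenylcyclohexa-2,4-dien-1-yl]-6-(methoxymethoxy)-7-prenylbenzofuran (diastereomer mixture) | CC(C)=CCC1C(O[Si](C)(C)C(C)(C)C)=CC(O[Si](C)(C)C(C)(C)C)=C(CC=C(C)C)C1c1cc2ccc(OCOC)c(CC=C(C)C)c2o1 | intermediate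
21 | 2-[3,5-bis(tert-butyldimethylsilyloxy)-2,6-diprenylphenyl]-6-(methoxymethoxy)-7-prenylbenzofuran | CC(C)=CCc1c(O[Si](C)(C)C(C)(C)C)cc(O[Si](C)(C)C(C)(C)C)c(CC=C(C)C)c1-c1cc2ccc(OCOC)c(CC=C(C)C)c2o1 | intermediate
22 | 2-[3,5-bis(tert-butyldimethylsilyloxy)-2,6-diprenylphenyl]-7-prenyl-6-(trimethylsilyloxy)benzofuran | CC(C)=CCc1c(O[Si](C)(C)C(C)(C)C)cc(O[Si](C)(C)C(C)(C)C)c(CC=C(C)C)c1-c1cc2ccc(O[Si](C)(C)C)c(CC=C(C)C)c2o1 | intermediate
23 | 5-(6-hydroxy-7-prenylbenzofuran-2-yl)-4,6-diprenylbenzene-1,3-diol | CC(C)=CCc1c(O)cc(O)c(CC=C(C)C)c1-c1cc2ccc(O)c(CC=C(C)C)c2o1 | target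

**Totals.** 12 steps in all. The longest linear sequence is 10 steps (1, 2, 3, 4, 5, 7, 9, 10, 11, 12); steps 6 and 8 prepare the two side components.

**Steps most likely to fail**

Step 9. Retro-Michael cleavage may outpace ring closure, because the tertiary malonate anion must form a quaternary carbon next to the benzofuranyl-bearing carbon; self-condensation of the enone through its methyl enolate could then take over. The fallback sets out from 13 and uses unsubstituted diethyl malonate 14 (NaOEt, EtOH, reflux), which creates only a tertiary centre and should give ethyl 2-[6-(methoxymethoxy)-7-prenylbenzofuran-2-yl]-4,6-dioxo-3-prenylcyclohexane-1-carboxylate F1. Saponification and decarboxylation as in step 10 would give 5-[6-(methoxymethoxy)-7-prenylbenzofuran-2-yl]-4-prenylcyclohexane-1,3-dione F2. Its dianion (LDA, 2.2 equiv, THF/DMPU, −78 °C), formed kinetically at the unsubstituted C6 methylene, would be alkylated at that γ-carbon with prenyl bromide 2, and the route is rejoined at 19.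

Step 11. The second silylation may stall at the hindered tetrasubstituted enol ether, or DDQ may oxidise the allylic positions of the prenyl groups or the electron-rich benzofuran instead of the diene. The fallback sets out from 19, which is silylated once (TBSCl, imidazole, DMF) to 3-[(tert-butyldimethylsilyl)oxy]-5-[6-(methoxymethoxy)-7-prenylbenzofuran-2-yl]-4,6-diprenylcyclohex-2-en-1-one F3, a single constitution because 19 is constitutionally symmetric. α′-Selenenylation (LDA, THF, −78 °C; PhSeBr) would give 3-[(tert-butyldimethylsilyl)oxy]-5-[6-(methoxymethoxy)-7-prenylbenzofuran-2-yl]-6-(phenylselanyl)-4,6-diprenylcyclohex-2-en-1-one F4. Oxidation (H2O2, pyridine, CH2Cl2, 0 °C) triggers selenoxide syn-elimination and tautomerisation to 3-[(tert-butyldimethylsilyl)oxy]-5-[6-(methoxymethoxy)-7-prenylbenzofuran-2-yl]-4,6-diprenylphenol F5. Silylation of the free phenol (TBSCl, imidazole, DMF) returns to 21.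

Step 1. O-alkylation, C5-alkylation and double prenylation may compete with the wanted C3-alkylation and leave little separable 3. The fallback sets out from 1, which is etherified at the non-chelated 4-OH with 3-chloro-3-methylbut-1-yne (K2CO3, KI, cat. CuI, acetone, reflux) to 2-hydroxy-4-[(2-methylbut-3-yn-2-yl)oxy]benzaldehyde F6. Semi-hydrogenation (H2, Lindlar catalyst, quinoline, EtOAc) would give 2-hydroxy-4-[(2-methylbut-3-en-2-yl)oxy]benzaldehyde F7. Heating (N,N-diethylaniline, about 130 °C) brings about an aromatic Claisen rearrangement, directed to C3 by the bond fixation of the chelated salicylaldehyde, and the route is rejoined at 3.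

**Further compounds**
F1 | step 9 | ethyl 2-[6-(methoxymethoxy)-7-prenylbenzofuran-2-yl]-4,6-dioxo-3-prenylcyclohexane-1-carboxylate (diastereomer mixture) | CCOC(=O)C1C(=O)CC(=O)C(CC=C(C)C)C1c1cc2ccc(OCOC)c(CC=C(C)C)c2o1
F2 | step 9 | 5-[6-(methoxymethoxy)-7-prenylbenzofuran-2-yl]-4-prenylcyclohexane-1,3-dione (diastereomer mixture) | O=C1CC(=O)C(CC=C(C)C)C(c2cc3ccc(OCOC)c(CC=C(C)C)c3o2)C1
F3 | step 11 | 3-[(tert-butyldimethylsilyl)oxy]-5-[6-(methoxymethoxy)-7-prenylbenzofuran-2-yl]-4,6-diprenylcyclohex-2-en-1-one (diastereomer mixture) | O=C1C=C(O[Si](C)(C)C(C)(C)C)C(CC=C(C)C)C(c2cc3ccc(OCOC)c(CC=C(C)C)c3o2)C1CC=C(C)C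
F4 | step 11 | 3-[(tert-butyldimethylsilyl)oxy]-5-[6-(methoxymethoxy)-7-prenylbenzofuran-2-yl]-6-(phenylselanyl)-4,6-diprenylcyclohex-2-en-1-one (diastereomer mixture) | O=C1C=C(O[Si](C)(C)C(C)(C)C)C(CC=C(C)C)C(c2cc3ccc(OCOC)c(CC=C(C)C)c3o2)C1(CC=C(C)C)[Se]c1ccccc1
F5 | step 11 | 3-[(tert-butyldimethylsilyl)oxy]-5-[6-(methoxymethoxy)-7-prenylbenzofuran-2-yl]-4,6-diprenylphenol | CC(C)=CCc1c(O)cc(O[Si](C)(C)C(C)(C)C)c(CC=C(C)C)c1-c1cc2ccc(OCOC)c(CC=C(C)C)c2o1
F6 | step 1 | 2-hydroxy-4-[(2-methylbut-3-yn-2-yl)oxy]benzaldehyde | O=Cc1ccc(OC(C)(C)C#C)cc1O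
F7 | step 1 | 2-hydroxy-4-[(2-methylbut-3-en-2-yl)oxy]benzaldehyde | O=Cc1ccc(OC(C)(C)C=C)cc1O
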